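Ring atoms are numbered C1 (tertiary carbinol) to C6, with Br and CH3 on C4 and Cl on C5; C7 is the exocyclic carbon on C1. The plan hinges on disconnecting C4–C5, retraced as a C4=C5 alkene: one ring-closing metathesis of an acyclic α-hydroxy ester carrying an allyl and a 3-methylbut-3-enyl arm builds the cyclohexene ring and its trisubstituted alkene together. It exploits the fact that C1, which in the ring sits between two almost equivalent CH2 arms (C2, C6), becomes an open-chain carbinol with three clearly different carbon groups once C4–C5 is cut, so catalytic allylation can set it; the alkene later converts the C1–OH face into the C5–Cl/C4–Br pair.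

Key step: step 3

Remark: the ring-closing precursor has to be the 5-methylhex-5-enoate, with two CH2 groups between the carbinol carbon and the isopropenyl unit; a 6-methylhept-6-enoate chain would close a seven-membered ring, so the shorter chain is the structure used.
Remark: atom labels C1–C7 in the text follow the numbering of the overview; locants inside compound names follow nomenclature rules.

Step 1
Reactants: 1 4-bromo-2-methylbut-1-ene; 2 dimethyl oxalate
Product: 4 methyl 5-methyl-2-oxohex-5-enoate, via 3-methylbut-3-enylmagnesium bromide 3 (not isolated)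
Conditions: Mg, THF, rt; then added to 2 (2 equiv), THF, −78 °C; sat. aq NH4Cl at −78 °C
Reagents that add atoms: none
Why: Grignard formation and mono-addition to a dialkyl oxalate, where the magnesium hemiketal alkoxide should survive at −78 °C and collapse to the α-keto ester only on quench, so that over-addition is avoided; no stereocentre is formed.

Step 2
Reactants: 4 methyl 5-methyl-2-oxohex-5-enoate; 5 allylboronic acid pinacol ester
Product: 6 methyl (2R)-2-hydroxy-5-methyl-2-(prop-2-en-1-yl)hex-5-enoate
Conditions: chiral valine-derived aminophenol catalyst (2.5 mol %, enantiomer directing Re-face addition), NaOt-Bu (5 mol %), MeOH (1.5 equiv), toluene, 22 °C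
Reagents that add atoms: none
Why: Catalytic enantioselective allylboration of an α-keto ester, in which the catalyst-bound allylboron should deliver allyl through a closed six-membered transition state to the Re face of the ketone (ester and alkyl arm being clearly different), setting C1 as (R).

Step 3
Reactants: 6 methyl (2R)-2-hydroxy-5-methyl-2-(prop-2-en-1-yl)hex-5-enoate
Product: 7 methyl (1R)-1-hydroxy-4-methylcyclohex-3-ene-1-carboxylate
Conditions: Grubbs second-generation catalyst (3 mol %), CH2Cl2 (0.02 M), 40 °C
Reagents that add atoms: none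
Why: Ring-closing olefin metathesis: the ruthenium benzylidene exchanges onto the unhindered monosubstituted allyl alkene, the resulting alkylidene adds across the tethered 1,1-disubstituted alkene to a ruthenacyclobutane, and cycloreversion delivers the C4=C5 alkene and Ru=CH2, which re-enters the cycle with loss of ethylene. The closest known reaction type is the closure of 1,7-dienes bearing one gem-disubstituted alkene to trisubstituted cyclohexenes with NHC–ruthenium catalysts. The single ring is closed as a six-membered carbocycle by joining the internal allyl carbon (C5) to the methyl-bearing alkene carbon (C4), the new double bond lying inside the ring. No stereocentre is created, and the quaternary C1 carbinol set in step 2 cannot epimerise. The selectivity required is cyclisation over intermolecular metathesis; it should be secured by the fully substituted C1 that presses the two arms together, by the strain-free ring size, by the reluctance of the 1,1-disubstituted alkene to cross-metathesise and by dilution, while the free tertiary hydroxyl and the ester are inert to the catalyst.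

Step 4
Reactants: 7 methyl (1R)-1-hydroxy-4-methylcyclohex-3-ene-1-carboxylate
Product: 8 methyl (1R,3S,4S)-3-chloro-4-methyl-7-oxabicyclo[2.2.1]heptane-1-carboxylate (oxygen bridge between C1 and C4, chlorine on C5 endo, anti to the bridge)
Conditions: NCS (1.1 equiv), Ph3P=S (10 mol %), CH2Cl2, 0 °C → rt
Reagents that add atoms: N-chlorosuccinimide, O=C1CCC(=O)N1Cl
Why: Chloroetherification (5-exo halocyclisation): chlorenium adds to C4=C5 and the C1 hydroxyl, tethered to one face, can only reach the Markovnikov carbon C4 anti to the incoming chlorine, which fixes the new C4–O bond cis to C1–O and the C5–Cl bond trans to it, attack at C5 being excluded because it would form an oxetane.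

Step 5
Reactants: 8 methyl (1R,3S,4S)-3-chloro-4-methyl-7-oxabicyclo[2.2.1]heptane-1-carboxylate
Product: 9 methyl (1R,3S,4S)-4-bromo-3-chloro-1-hydroxy-4-methylcyclohexane-1-carboxylate (Br cis to OH, Cl trans to both)
Conditions: BBr3 (1.2 equiv), CH2Cl2, −78 → −20 °C; then H2O
Reagents that add atoms: boron tribromide, BrB(Br)Br
Why: Proposed new method: boron coordinates the bridging oxygen and only the C4–O bond can ionise (C1–O is α to the ester); the endo chlorine on C5, antiperiplanar to the breaking bond, should bridge to C4 as a chloronium ion, which bromide opens at the tertiary carbon anti to chlorine, so that Br takes the face the oxygen left (net retention at C4) and the trans C4–Br/C5–Cl pair results with the C1 hydroxyl freed; the closest known reaction types are the cleavage of cineole-type bridged tertiary ethers to tertiary bromides by BBr3 or HBr and substitution with retention through neighbouring-halogen participation.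

Step 6
Reactants: 9 methyl (1R,3S,4S)-4-bromo-3-chloro-1-hydroxy-4-methylcyclohexane-1-carboxylate
Product: 11 (1R,3S,4S)-4-bromo-3-chloro-4-methyl-1-[3-(trimethylsilyl)prop-1-en-2-yl]cyclohexan-1-ol, via bis(silylmethyl) carbinol 10 (not isolated)
Conditions: TMSCH2MgCl (5 equiv), CeCl3 (5 equiv), THF, −78 °C → rt; then SiO2, CH2Cl2, rt
Reagents that add atoms: (trimethylsilyl)methylmagnesium chloride, C[Si](C)(C)C[Mg]Cl
Why: Cerium-mediated double addition of the silylmethyl Grignard reagent to the ester, then Peterson elimination of one β-hydroxysilane arm on silica (ester-to-allylsilane conversion), in which the weakly basic organocerium should spare the tertiary bromide and the first equivalent only deprotonates the C1 hydroxyl; no stereocentre is formed or touched.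

Step 7
Reactants: 11 (1R,3S,4S)-4-bromo-3-chloro-4-methyl-1-[3-(trimethylsilyl)prop-1-en-2-yl]cyclohexan-1-ol
Product: 12 {[(1R,3S,4S)-4-bromo-3-chloro-4-methyl-1-[3-(trimethylsilyl)prop-1-en-2-yl]cyclohexyl]oxy}trimethylsilane
Conditions: TMSOTf (1.3 equiv), Et3N (2 equiv), CH2Cl2, −78 °C
Reagents that add atoms: trimethylsilyl trifluoromethanesulfonate, C[Si](C)(C)OS(=O)(=O)C(F)(F)F
Why: Silylation of a tertiary alcohol with a silyl triflate and amine base, needed so that no free hydroxyl consumes the silylium catalyst or protodesilylates the allylsilane in step 8; no stereocentre is affected.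

Step 8
Reactants: 12 {[(1R,3S,4S)-4-bromo-3-chloro-4-methyl-1-[3-(trimethylsilyl)prop-1-en-2-yl]cyclohexyl]oxy}trimethylsilane; 13 3-methylbut-2-enal
Product: 15 (4S)-2-[(1R,3S,4S)-4-bromo-3-chloro-1-hydroxy-4-methylcyclohexyl]-6-methylhepta-1,5-dien-4-ol, via bis(trimethylsilyl) ether 14 (not isolated)
Conditions: chiral imidodiphosphorimidate (IDPi) acid catalyst (2 mol %, enantiomer directing Si-face addition), 13 (1.5 equiv), toluene, −78 °C; then TBAF, AcOH, THF, 0 °C
Reagents that add atoms: none
Why: Catalytic enantioselective Hosomi–Sakurai allylation under silylium counteranion-directed catalysis with a 2-substituted allyltrimethylsilane, in which the confined chiral anion pairs with the O-silylated aldehyde and should expose its Si face to the allylsilane terminus, setting the side-chain carbinol as (S) under catalyst control (the remote ring centres exert little bias), after which buffered fluoride removes both silyl groups without base-induced loss of HBr.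

Compound list
1 | 4-bromo-2-methylbut-1-ene | C=C(C)CCBr | starting material
2 | dimethyl oxalate | COC(=O)C(=O)OC | starting material
3 | (3-methylbut-3-en-1-yl)magnesium bromide | C=C(C)CC[Mg]Br | intermediate (not isolated)
4 | methyl 5-methyl-2-oxohex-5-enoate | COC(=O)C(=O)CCC(C)=C | intermediate
5 | allylboronic acid pinacol ester (2-allyl-4,4,5,5-tetramethyl-1,3,2-dioxaborolane) | C=CCB1OC(C)(C)C(C)(C)O1 | starting material
6 | methyl (2R)-2-hydroxy-5-methyl-2-(prop-2-en-1-yl)hex-5-enoate | COC(=O)[C@@](CC=C)(O)CCC(C)=C | intermediate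
7 | methyl (1R)-1-hydroxy-4-methylcyclohex-3-ene-1-carboxylate | COC(=O)[C@@]1(O)CCC(C)=CC1 | intermediate
8 | methyl (1R,3S,4S)-3-chloro-4-methyl-7-oxabicyclo[2.2.1]heptane-1-carboxylate | COC(=O)[C@]12CC[C@](C)(O1)[C@@H](Cl)C2 | intermediate
9 | methyl (1R,3S,4S)-4-bromo-3-chloro-1-hydroxy-4-methylcyclohexane-1-carboxylate | COC(=O)[C@@]1(O)CC[C@](C)(Br)[C@@H](Cl)C1 | intermediate
10 | (1R,3S,4S)-4-bromo-3-chloro-1-[2-hydroxy-1,3-bis(trimethylsilyl)propan-2-yl]-4-methylcyclohexan-1-ol | C[Si](C)(C)CC(O)(C[Si](C)(C)C)[C@@]1(O)CC[C@](C)(Br)[C@@H](Cl)C1 | intermediate (not isolated)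
11 | (1R,3S,4S)-4-bromo-3-chloro-4-methyl-1-[3-(trimethylsilyl)prop-1-en-2-yl]cyclohexan-1-ol | C=C(C[Si](C)(C)C)[C@@]1(O)CC[C@](C)(Br)[C@@H](Cl)C1 | intermediate
12 | {[(1R,3S,4S)-4-bromo-3-chloro-4-methyl-1-[3-(trimethylsilyl)prop-1-en-2-yl]cyclohexyl]oxy}trimethylsilane | C=C(C[Si](C)(C)C)[C@@]1(O[Si](C)(C)C)CC[C@](C)(Br)[C@@H](Cl)C1 | intermediate
13 | 3-methylbut-2-enal | CC(C)=CC=O | starting material
14 | {[(4S)-2-[(1R,3S,4S)-4-bromo-3-chloro-4-methyl-1-(trimethylsilyloxy)cyclohexyl]-6-methylhepta-1,5-dien-4-yl]oxy}trimethylsilane | C=C(C[C@H](O[Si](C)(C)C)C=C(C)C)[C@@]1(O[Si](C)(C)C)CC[C@](C)(Br)[C@@H](Cl)C1 | intermediate (not isolated)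
15 | (4S)-2-[(1R,3S,4S)-4-bromo-3-chloro-1-hydroxy-4-methylcyclohexyl]-6-methylhepta-1,5-dien-4-ol | C=C(C[C@H](O)C=C(C)C)[C@@]1(O)CC[C@](C)(Br)[C@@H](Cl)C1 | target

Total step count: 8. Longest linear sequence: 8 steps (from 1 and 2 to 15).

Steps most likely to fail

1. Step 5 (bears the label). The β-chloro cation may open instead of staying bridged, so that bromide enters on either face of C4. It may also lose a proton, or the ether may resist ionisation at temperatures the ester tolerates. Fallback with known chemistry, setting out from 7 and coming back at 9 (it also avoids the chlorocyclisation of step 4): vanadium-catalysed hydroxyl-directed epoxidation of 7 (VO(acac)2, t-BuOOH, CH2Cl2) should give methyl (1R,3R,6S)-3-hydroxy-6-methyl-7-oxabicyclo[4.1.0]heptane-3-carboxylate F1, with the epoxide syn to the hydroxyl. Amide-base isomerisation of the epoxide (Et2AlTMP, toluene, 0 °C) should give methyl (1R,3R)-1,3-dihydroxy-4-methylidenecyclohexane-1-carboxylate F2. Appel chlorination (PPh3, CCl4) should invert the secondary allylic carbinol to methyl (1R,3S)-3-chloro-1-hydroxy-4-methylidenecyclohexane-1-carboxylate F3. Markovnikov addition of HBr (CH2Cl2, −78 °C), with bromide entering axially and anti to chlorine, should return 9.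

2. Step 8. The bulky quaternary substituent at the 2-position of the allylsilane may slow turnover or erode facial selectivity at the aldehyde. The allylic silyl ethers may also ionise under the silylium catalyst. Fallback setting out from 12 and coming back at 15, with the carbinol set by reduction instead of allylation: an unselective Hosomi–Sakurai reaction with 13 (BF3·OEt2, CH2Cl2, −78 °C) should give 2-[(1R,3S,4S)-4-bromo-3-chloro-4-methyl-1-(trimethylsilyloxy)cyclohexyl]-6-methylhepta-1,5-dien-4-ol F4 as a mixture of carbinol epimers. Buffered Dess–Martin oxidation should give 2-[(1R,3S,4S)-4-bromo-3-chloro-4-methyl-1-(trimethylsilyloxy)cyclohexyl]-6-methylhepta-1,5-dien-4-one F5. CBS reduction ((R)-Me-oxazaborolidine, catecholborane, toluene, −78 °C) should give (4S)-2-[(1R,3S,4S)-4-bromo-3-chloro-4-methyl-1-(trimethylsilyloxy)cyclohexyl]-6-methylhepta-1,5-dien-4-ol F6. TBAF/AcOH should then give 15.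

3. Step 6. The sequence may stall after the first addition through enolisation of the β-silyl ketone, or the organometallic may act as a base and eliminate HBr from the tertiary bromide. Fallback setting out from 9 and coming back at 12, with the allylsilane made by cross-coupling instead of double addition: amidation (MeNHOMe·HCl, i-PrMgCl, THF, −20 °C) should give (1R,3S,4S)-4-bromo-3-chloro-1-hydroxy-N-methoxy-N,4-dimethylcyclohexane-1-carboxamide F7. MeMgBr (THF, 0 °C) should give 1-[(1R,3S,4S)-4-bromo-3-chloro-1-hydroxy-4-methylcyclohexyl]ethan-1-one F8. 1-(Trimethylsilyl)imidazole should give 1-[(1R,3S,4S)-4-bromo-3-chloro-4-methyl-1-(trimethylsilyloxy)cyclohexyl]ethan-1-one F9. Tf2O with 2,6-di-tert-butyl-4-methylpyridine (CH2Cl2, 0 °C) should give 1-[(1R,3S,4S)-4-bromo-3-chloro-4-methyl-1-(trimethylsilyloxy)cyclohexyl]ethenyl trifluoromethanesulfonate F10. Kumada coupling with TMSCH2MgCl (Pd(PPh3)4, THF, rt) should give 12.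

Further compounds
F1 | step 5 | methyl (1R,3R,6S)-3-hydroxy-6-methyl-7-oxabicyclo[4.1.0]heptane-3-carboxylate | COC(=O)[C@@]1(O)CC[C@]2(C)O[C@@H]2C1
F2 | step 5 | methyl (1R,3R)-1,3-dihydroxy-4-methylidenecyclohexane-1-carboxylate | COC(=O)[C@@]1(O)CCC(=C)[C@H](O)C1
F3 | step 5 | methyl (1R,3S)-3-chloro-1-hydroxy-4-methylidenecyclohexane-1-carboxylate | COC(=O)[C@@]1(O)CCC(=C)[C@@H](Cl)C1
F4 | step 8 | 2-[(1R,3S,4S)-4-bromo-3-chloro-4-methyl-1-(trimethylsilyloxy)cyclohexyl]-6-methylhepta-1,5-dien-4-ol (carbinol epimers) | C=C(CC(O)C=C(C)C)[C@@]1(O[Si](C)(C)C)CC[C@](C)(Br)[C@@H](Cl)C1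
F5 | step 8 | 2-[(1R,3S,4S)-4-bromo-3-chloro-4-methyl-1-(trimethylsilyloxy)cyclohexyl]-6-methylhepta-1,5-dien-4-one | C=C(CC(=O)C=C(C)C)[C@@]1(O[Si](C)(C)C)CC[C@](C)(Br)[C@@H](Cl)C1
F6 | step 8 | (4S)-2-[(1R,3S,4S)-4-bromo-3-chloro-4-methyl-1-(trimethylsilyloxy)cyclohexyl]-6-methylhepta-1,5-dien-4-ol | C=C(C[C@H](O)C=C(C)C)[C@@]1(O[Si](C)(C)C)CC[C@](C)(Br)[C@@H](Cl)C1
F7 | step 6 | (1R,3S,4S)-4-bromo-3-chloro-1-hydroxy-N-methoxy-N,4-dimethylcyclohexane-1-carboxamide | CON(C)C(=O)[C@@]1(O)CC[C@](C)(Br)[C@@H](Cl)C1
F8 | step 6 | 1-[(1R,3S,4S)-4-bromo-3-chloro-1-hydroxy-4-methylcyclohexyl]ethan-1-one | CC(=O)[C@@]1(O)CC[C@](C)(Br)[C@@H](Cl)C1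
F9 | step 6 | 1-[(1R,3S,4S)-4-bromo-3-chloro-4-methyl-1-(trimethylsilyloxy)cyclohexyl]ethan-1-one | CC(=O)[C@@]1(O[Si](C)(C)C)CC[C@](C)(Br)[C@@H](Cl)C1
F10 | step 6 | 1-[(1R,3S,4S)-4-bromo-3-chloro-4-methyl-1-(trimethylsilyloxy)cyclohexyl]ethenyl trifluoromethanesulfonate | C=C(OS(=O)(=O)C(F)(F)F)[C@@]1(O[Si](C)(C)C)CC[C@](C)(Br)[C@@H](Cl)C1
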